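**Plan**
- Locants: C1 carries C7H2OBz, C2 is the vinylic CH, and C3–C6 are the oxygenated ring carbons (benzoate on O5). With the ring drawn C1→C6 clockwise, O3 and O6 point up (β) and O4 and O5 point down (α).
- Cuts, in order: the two benzoates and the C1=C2 alkene go back to a tertiary C1 carbinol. C1–C7 is then cut (hydroxymethyl anion equivalent plus C1 ketone). Last, the ring bond C2–C3 is cut by a retro-aldol to an acyclic 1,5-keto aldehyde.
- Enabling feature: C2 is the only carbon of the six-membered carbocycle that bears no substituent. It lies between C1, the latent ketone, and the C3 carbinol. The triad C4–C6 (O4/O5 cis, O5/O6 trans) is C2–C4 of L-rhamnose, so the rhamnose methyl is C2, its C5 is C1 and its C1 is C3.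
- Forward: L-rhamnose is marked at O3 with PMB (the later ring-benzoate site), opened to the 1,5-diol and doubly oxidised. The aldol closes the only ring. C7 is added, both benzoates go on in one operation, the alkene is made by dehydration, and the remaining ethers are cleaved.
- Stereochemistry: C4, C5 and C6 come unchanged from L-rhamnose. C3 is set in the aldol (axial hydroxyl, trans to O4 and O5). The C1 carbinol centre is transient.

Key step: step 7

Assumption: the transient C1 centre of 18, 19, 20 and 22 is drawn as the 1β-alcohol expected from α-face attack on the magnesium-chelated ketone; step 13 erases this centre.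

Step 1
Reactants: 1 L-rhamnose (monohydrate); 2 allyl alcohol
Product: 3 allyl α-L-rhamnopyranoside
Conditions: 2 (solvent), TfOH (5 mol %), 80 °C
Reagents that add atoms: allyl alcohol (2), C=CCO
Why: Fischer glycosidation under thermodynamic control should favour the axial α-glycoside through the anomeric effect, and the allyl aglycone can later be removed without the hot mineral acid that a 4-methoxybenzyl ether would not survive.

Step 2
Reactants: 3 allyl α-L-rhamnopyranoside; 4 4-methoxybenzyl chloride
Product: 6 allyl 3-O-(4-methoxybenzyl)-α-L-rhamnopyranoside, via stannylene acetal 5 (not isolated)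
Conditions: Bu2SnO, toluene, reflux (Dean–Stark); then 4, CsF, DMF, rt
Reagents that add atoms: 4-methoxybenzyl chloride (4), COc1ccc(CCl)cc1; dibutyltin oxide, CCCC[Sn](=O)CCCC (kept only in 5)
Why: In this stannylene-directed alkylation the tin acetal forms on the cis-2,3-diol and activates the equatorial O3, so only the oxygen that becomes O5 of the target receives the oxidatively removable ether.

Step 3
Reactants: 6 allyl 3-O-(4-methoxybenzyl)-α-L-rhamnopyranoside; 7 benzyl bromide
Product: 8 allyl 2,4-di-O-benzyl-3-O-(4-methoxybenzyl)-α-L-rhamnopyranoside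
Conditions: NaH, 7, DMF, 0 °C to rt
Reagents that add atoms: benzyl bromide (7), BrCc1ccccc1
Why: Williamson etherification caps the two remaining hydroxyls, and the allyl glycoside and the PMB ether are inert to NaH.

Step 4
Reactants: 8 allyl 2,4-di-O-benzyl-3-O-(4-methoxybenzyl)-α-L-rhamnopyranoside
Product: 10 2,4-di-O-benzyl-3-O-(4-methoxybenzyl)-L-rhamnopyranose (anomer mixture), via prop-1-enyl glycoside 9 (not isolated)
Conditions: [Ir(cod)(PMePh2)2]PF6 (2 mol %, pre-activated with H2), THF, rt; then 0.5 M aq HCl, acetone, rt to 40 °C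
Reagents that add atoms: none
Why: Metal-hydride-catalysed allyl-to-propenyl isomerisation followed by enol ether hydrolysis frees the anomeric hydroxyl under conditions that benzyl and PMB ethers tolerate.

Step 5
Reactants: 10 2,4-di-O-benzyl-3-O-(4-methoxybenzyl)-L-rhamnopyranose
Product: 11 2,4-di-O-benzyl-3-O-(4-methoxybenzyl)-L-rhamnitol (free 1-OH and 5-OH)
Conditions: NaBH4, EtOH–THF, 0 °C to rt
Reagents that add atoms: none
Why: Borohydride reduces the open-chain aldehyde tautomer of the lactol and so exposes the 1,5-diol without touching a stereocentre.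

Step 6
Reactants: 11 2,4-di-O-benzyl-3-O-(4-methoxybenzyl)-L-rhamnitol
Product: 12 2,4-di-O-benzyl-6-deoxy-3-O-(4-methoxybenzyl)-L-lyxo-hexos-5-ulose
Conditions: (COCl)2, DMSO, CH2Cl2, −78 °C; iPr2NEt, −78 to −20 °C; cold pH 7 buffer; used crude
Reagents that add atoms: none
Why: In this double Swern oxidation both hydroxyls are activated before base is added, so no hydroxy aldehyde can close to a lactol and over-oxidise to the lactone, and the cold hindered base limits epimerisation next to the carbonyls.

Step 7
Reactants: 12 2,4-di-O-benzyl-6-deoxy-3-O-(4-methoxybenzyl)-L-lyxo-hexos-5-ulose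
Product: 13 (2R,3S,4S,5R)-2,4-bis(benzyloxy)-5-hydroxy-3-(4-methoxybenzyloxy)cyclohexan-1-one (target locants: C1 ketone, 3β-OH, 4α-OBn, 5α-OPMB, 6β-OBn)
Conditions: D-proline (30 mol %), DMSO, rt
Reagents that add atoms: none
Why: D-Proline condenses with the methyl ketone to the less substituted enamine (N–C1=C2H2), C2 adds to the C3 aldehyde while the carboxyl proton passes to the aldehyde oxygen, and iminium hydrolysis releases 13 and the catalyst; this is the direct amine-catalysed intramolecular aldol known for sugar-derived 1,5-dicarbonyl compounds, and it matches the ring-forming stage of the Ferrier carbocyclisation, reached here without a metal because the 6-deoxy sugar already holds the methyl ketone. The one ring closes in the 6-(enolendo)-exo-trig mode, and site selectivity is built in because bond formation from either other α-carbon (C6 onto C3, or C4 onto C1) would give a cyclobutane. Since O4 and O5 are cis, the three ethers cannot all be equatorial, and the chain should fold into the chair that copies the 1C4 chair of L-rhamnopyranose, with O5 and O6 equatorial and only O4 axial. The proton bridge holds the aldehyde oxygen gauche to C1, that is axial, so the new hydroxyl ends trans-diaxial to O4 and trans to O5 (3R), the relationship also found in Ferrier cyclisations, whereas the flipped chair would set O3 and O5 syn-axial. In an enolendo closure the aldehyde substituent C4 is forced gauche rather than anti to C1, which reverses the aldehyde face usually taken by a proline enamine, and it is the anti enamine of D-proline that holds its carboxyl group over the β face where O3 lies in this chair, so catalyst and substrate should reinforce each other. The step must stay under kinetic control, because the 3-equatorial epimer is probably more stable and because loss of water, β-elimination of O5 and epimerisation at C4 or C6 open up under stronger base; a weakly basic catalyst at room temperature and the reluctance of α-branched α,β-dialkoxy aldehydes to form enamines are relied on for this.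

Step 8
Reactants: 13 aldol (3β-OH ketone); 14 tert-butyldimethylsilyl triflate
Product: 15 3-O-TBS ether of 13 (3β-OTBS, 4α-OBn, 5α-OPMB, 6β-OBn cyclohexan-1-one)
Conditions: 14, 2,6-lutidine, CH2Cl2, −78 to −20 °C
Reagents that add atoms: tert-butyldimethylsilyl triflate (14), CC(C)(C)[Si](C)(C)OS(=O)(=O)C(F)(F)F
Why: Silyl triflate silylation with a weak hindered base caps the axial hydroxyl at low temperature, where a β-hydroxy ketone should neither retro-aldolise nor eliminate.

Step 9
Reactants: 15 3-O-TBS ketone; 16 (chloromethyl)isopropoxydimethylsilane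
Product: 18 1β-hydroxy-1α-[(isopropoxydimethylsilyl)methyl] adduct of 15, via silylmethyl Grignard reagent 17 (not isolated)
Conditions: 16, Mg, THF, reflux; then 15, THF, −78 to 0 °C
Reagents that add atoms: (chloromethyl)isopropoxydimethylsilane (16), CC(C)O[Si](C)(C)CCl; magnesium, [Mg] (kept only in 17)
Why: This Grignard addition is the first stage of nucleophilic hydroxymethylation: the weakly basic silylmethyl reagent adds rather than enolises, and magnesium chelation between C1=O and the equatorial O6, together with the axial 3-OTBS group shielding the β face, should send C7 to the α face.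

Step 10
Reactants: 18 silylmethyl carbinol
Product: 19 1β-hydroxy-1α-(hydroxymethyl) diol (3β-OTBS, 4α-OBn, 5α-OPMB, 6β-OBn)
Conditions: 30% aq H2O2, KF, KHCO3, THF–MeOH (1:1), rt
Reagents that add atoms: hydrogen peroxide, OO
Why: Tamao–Fleming oxidation replaces the C7–Si bond by C7–OH under mildly basic conditions that a secondary TBS ether and the benzyl-type ethers withstand.

Step 11
Reactants: 19 diol
Product: 20 1β,5α,7-triol (3β-OTBS, 4α-OBn, 6β-OBn)
Conditions: DDQ, CH2Cl2–pH 7 buffer (10:1), 0 °C
Reagents that add atoms: none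
Why: Oxidative PMB cleavage with DDQ attacks only the electron-rich benzyl ether, and O1 lies trans to O5, so it cannot trap the intermediate oxocarbenium ion as an acetal.

Step 12
Reactants: 20 triol; 21 benzoyl chloride
Product: 22 5,7-di-O-benzoate with free tertiary 1β-OH (3β-OTBS, 4α-OBn, 6β-OBn)
Conditions: 21 (2.5 equiv), pyridine, DMAP (cat.), 0 °C to rt
Reagents that add atoms: benzoyl chloride (21), O=C(Cl)c1ccccc1
Why: DMAP-catalysed acylation takes the primary O7 and the secondary O5 in one operation, while the tertiary hydroxyl beside the axial silyl ether should stay free.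

Step 13
Reactants: 22 tertiary alcohol dibenzoate
Product: 23 [3β-(TBS-oxy)-4α,6β-bis(benzyloxy)-5α-(benzoyloxy)cyclohex-1-en-1-yl]methyl benzoate
Conditions: Burgess reagent (MeO2CN−SO2N+Et3), toluene, 70 °C
Reagents that add atoms: none
Why: Burgess dehydration is a syn elimination of the sulfamate ester, and O1 (β) has a cis hydrogen on C2 but none on C6 (H6 is α), so the ring alkene can form only toward C2, while loss of a C7 hydrogen would give a less favoured exocyclic enol ester.

Step 14
Reactants: 23 silyl ether alkene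
Product: 24 [4α,6β-bis(benzyloxy)-5α-(benzoyloxy)-3β-hydroxycyclohex-1-en-1-yl]methyl benzoate
Conditions: HF·pyridine, pyridine–THF, 0 °C to rt
Reagents that add atoms: none
Why: Fluoride desilylation in an acidic buffer frees O3 at a stage where no free hydroxyl adjoins a benzoate, so acyl migration has no path.

Step 15
Reactants: 24 dibenzyl ether
Product: 25 [(3R,4S,5R,6S)-5-(benzoyloxy)-3,4,6-trihydroxycyclohex-1-en-1-yl]methyl benzoate (target)
Conditions: BCl3, C6HMe5, CH2Cl2, −78 °C; MeOH quench
Reagents that add atoms: none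
Why: Lewis acid debenzylation with BCl3 and pentamethylbenzene as a non-basic benzyl cation scavenger should cleave both benzyl ethers at low temperature without touching the alkene, the allylic benzoate or the ring benzoate, which hydrogenolysis could not do.

**Compound list**

1 | L-rhamnose (6-deoxy-L-mannose, sold as the monohydrate, drawn open-chain) | O=C[C@H](O)[C@H](O)[C@@H](O)[C@@H](O)C | starting material
2 | allyl alcohol | C=CCO | starting material
3 | allyl α-L-rhamnopyranoside | C=CCO[C@H]1[C@H](O)[C@H](O)[C@@H](O)[C@H](C)O1 | intermediate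
4 | 4-methoxybenzyl chloride | COc1ccc(CCl)cc1 | starting material
5 | allyl 2,3-O-dibutylstannylene-α-L-rhamnopyranoside | C=CCO[C@H]1[C@@H]2O[Sn](CCCC)(CCCC)O[C@@H]2[C@@H](O)[C@H](C)O1 | intermediate
6 | allyl 3-O-(4-methoxybenzyl)-α-L-rhamnopyranoside | C=CCO[C@H]1[C@H](O)[C@H](OCc2ccc(OC)cc2)[C@@H](O)[C@H](C)O1 | intermediate
7 | benzyl bromide | BrCc1ccccc1 | starting material
8 | allyl 2,4-di-O-benzyl-3-O-(4-methoxybenzyl)-α-L-rhamnopyranoside | C=CCO[C@H]1[C@H](OCc2ccccc2)[C@H](OCc2ccc(OC)cc2)[C@@H](OCc2ccccc2)[C@H](C)O1 | intermediate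
9 | (E)-prop-1-enyl 2,4-di-O-benzyl-3-O-(4-methoxybenzyl)-α-L-rhamnopyranoside | C/C=C/O[C@H]1[C@H](OCc2ccccc2)[C@H](OCc2ccc(OC)cc2)[C@@H](OCc2ccccc2)[C@H](C)O1 | intermediate
10 | 2,4-di-O-benzyl-3-O-(4-methoxybenzyl)-L-rhamnopyranose (anomer mixture) | OC1[C@H](OCc2ccccc2)[C@H](OCc2ccc(OC)cc2)[C@@H](OCc2ccccc2)[C@H](C)O1 | intermediate
11 | 2,4-di-O-benzyl-3-O-(4-methoxybenzyl)-L-rhamnitol | OC[C@H](OCc1ccccc1)[C@H](OCc1ccc(OC)cc1)[C@@H](OCc1ccccc1)[C@@H](O)C | intermediate
12 | 2,4-di-O-benzyl-6-deoxy-3-O-(4-methoxybenzyl)-L-lyxo-hexos-5-ulose | O=C[C@H](OCc1ccccc1)[C@H](OCc1ccc(OC)cc1)[C@@H](OCc1ccccc1)C(C)=O | intermediate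
13 | (2R,3S,4S,5R)-2,4-bis(benzyloxy)-5-hydroxy-3-(4-methoxybenzyloxy)cyclohexan-1-one | O=C1C[C@@H](O)[C@H](OCc2ccccc2)[C@H](OCc2ccc(OC)cc2)[C@H]1OCc1ccccc1 | intermediate
14 | tert-butyldimethylsilyl triflate | CC(C)(C)[Si](C)(C)OS(=O)(=O)C(F)(F)F | starting material
15 | 3-O-TBS ether of 13 | O=C1C[C@@H](O[Si](C)(C)C(C)(C)C)[C@H](OCc2ccccc2)[C@H](OCc2ccc(OC)cc2)[C@H]1OCc1ccccc1 | intermediate
16 | (chloromethyl)isopropoxydimethylsilane | CC(C)O[Si](C)(C)CCl | starting material
17 | (isopropoxydimethylsilyl)methylmagnesium chloride | CC(C)O[Si](C)(C)C[Mg]Cl | intermediate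
18 | 1β-hydroxy-1α-[(isopropoxydimethylsilyl)methyl] adduct of 15 | O[C@@]1(C[Si](C)(C)OC(C)C)C[C@@H](O[Si](C)(C)C(C)(C)C)[C@H](OCc2ccccc2)[C@H](OCc2ccc(OC)cc2)[C@H]1OCc1ccccc1 | intermediate
19 | 1β-hydroxy-1α-(hydroxymethyl) diol | O[C@@]1(CO)C[C@@H](O[Si](C)(C)C(C)(C)C)[C@H](OCc2ccccc2)[C@H](OCc2ccc(OC)cc2)[C@H]1OCc1ccccc1 | intermediate
20 | 1β,5α,7-triol | O[C@@]1(CO)C[C@@H](O[Si](C)(C)C(C)(C)C)[C@H](OCc2ccccc2)[C@H](O)[C@H]1OCc1ccccc1 | intermediate
21 | benzoyl chloride | O=C(Cl)c1ccccc1 | starting material
22 | 5,7-di-O-benzoate with free 1β-OH | O[C@@]1(COC(=O)c2ccccc2)C[C@@H](O[Si](C)(C)C(C)(C)C)[C@H](OCc2ccccc2)[C@H](OC(=O)c2ccccc2)[C@H]1OCc1ccccc1 | intermediate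
23 | 3-O-TBS-4,6-di-O-benzyl ether of the target | O=C(OCC1=C[C@@H](O[Si](C)(C)C(C)(C)C)[C@H](OCc2ccccc2)[C@H](OC(=O)c2ccccc2)[C@H]1OCc1ccccc1)c1ccccc1 | intermediate
24 | 4,6-di-O-benzyl ether of the target | O=C(OCC1=C[C@@H](O)[C@H](OCc2ccccc2)[C@H](OC(=O)c2ccccc2)[C@H]1OCc1ccccc1)c1ccccc1 | intermediate
25 | [(3R,4S,5R,6S)-5-(benzoyloxy)-3,4,6-trihydroxycyclohex-1-en-1-yl]methyl benzoate | O=C(OCC1=C[C@@H](O)[C@H](O)[C@H](OC(=O)c2ccccc2)[C@H]1O)c1ccccc1 | target

Total step count: 15. Longest linear sequence: 15 steps (1 to 25).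

**Steps most likely to fail**

**Step 7** may suffer from poor facial selectivity at the aldehyde, or from loss of water from the β-hydroxy ketone during the reaction. The fallback gives up stereocontrol in the ring closure and sets C3 afterwards.
- It sets out from 12, which is cyclised with Et3N in CH2Cl2. This gives 13 mixed with the 3-epi aldol F1.
- The crude mixture is treated with MsCl and Et3N at 0 °C. The resulting C3 mesylates F2 eliminate in the same flask to 4α,6β-bis(benzyloxy)-5α-(4-methoxybenzyloxy)cyclohex-2-en-1-one F3.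
- Weitz–Scheffer epoxidation (H2O2, benzyltrimethylammonium hydroxide, THF–MeOH, 0 °C) should take place anti to the pseudo-axial O4 and give the 2β,3β-epoxy ketone F4.
- Reductive opening at the α-carbon with (PhSe)2, NaBH4 and AcOH in EtOH leaves the C3–O bond untouched, and the route is rejoined at 13.

**Step 13** may eliminate in the wrong direction (toward C7, or toward C6 after ionisation), or the neighbouring C7 benzoate may capture the developing C1 cation. The fallback builds the alkene before any ester is present.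
- It sets out from 15. Corey–Chaykovsky methylenation (Me3SI, NaH, DMSO–THF, 0 °C) should give the spiro-epoxide F5, with C7 on the α face and oxygen on the β face.
- Epoxide-to-allylic-alcohol isomerisation with Et2Al(TMP), made from Et2AlCl and lithium 2,2,6,6-tetramethylpiperidide in toluene at 0 °C, is a syn elimination. It can reach only the β hydrogen on C2 and gives the allylic alcohol F6.
- DDQ in buffered CH2Cl2 removes the PMB group to give the 5,7-diol F7.
- Double benzoylation (21, pyridine, DMAP) rejoins the route at 23.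

**Step 15** may fail through ionisation of the allylic C–O bonds, acyl migration under the Lewis acid, or incomplete debenzylation. The fallback removes the benzyl groups by hydrogenolysis while the ring is still saturated.
- It sets out from 22. H2 over Pd(OH)2/C in EtOAc gives the 1,4,6-triol F8.
- TESOTf (2.2 equiv) and 2,6-lutidine in CH2Cl2 at −78 °C protect the two secondary hydroxyls as the 4,6-bis-TES ether F9.
- Burgess dehydration as in step 13 gives the tris-silyl alkene F10.
- HF·pyridine in THF removes all three silyl groups, and the route is rejoined at 25.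

Further compounds
F1 | step 7 | 3-epi aldol (3α-OH epimer of 13) | O=C1C[C@H](O)[C@H](OCc2ccccc2)[C@H](OCc2ccc(OC)cc2)[C@H]1OCc1ccccc1
F2 | step 7 | C3 mesylates of the aldol mixture (both C3 epimers) | O=C1CC(OS(C)(=O)=O)[C@H](OCc2ccccc2)[C@H](OCc2ccc(OC)cc2)[C@H]1OCc1ccccc1
F3 | step 7 | 4α,6β-bis(benzyloxy)-5α-(4-methoxybenzyloxy)cyclohex-2-en-1-one | O=C1C=C[C@H](OCc2ccccc2)[C@H](OCc2ccc(OC)cc2)[C@H]1OCc1ccccc1
F4 | step 7 | 2β,3β-epoxy ketone | O=C1[C@H]2O[C@H]2[C@H](OCc2ccccc2)[C@H](OCc2ccc(OC)cc2)[C@H]1OCc1ccccc1
F5 | step 13 | spiro-epoxide of 15 (C7 α, O β) | C1O[C@]12C[C@@H](O[Si](C)(C)C(C)(C)C)[C@H](OCc3ccccc3)[C@H](OCc3ccc(OC)cc3)[C@H]2OCc2ccccc2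
F6 | step 13 | allylic alcohol (7-OH, 3β-OTBS, 4α-OBn, 5α-OPMB, 6β-OBn) | OCC1=C[C@@H](O[Si](C)(C)C(C)(C)C)[C@H](OCc2ccccc2)[C@H](OCc2ccc(OC)cc2)[C@H]1OCc1ccccc1
F7 | step 13 | 5,7-diol (3β-OTBS, 4α-OBn, 6β-OBn) | OCC1=C[C@@H](O[Si](C)(C)C(C)(C)C)[C@H](OCc2ccccc2)[C@H](O)[C@H]1OCc1ccccc1
F8 | step 15 | 1,4,6-triol 5,7-dibenzoate (3β-OTBS) | O[C@@]1(COC(=O)c2ccccc2)C[C@@H](O[Si](C)(C)C(C)(C)C)[C@H](O)[C@H](OC(=O)c2ccccc2)[C@H]1O
F9 | step 15 | 4,6-bis-TES ether of F8 | O[C@@]1(COC(=O)c2ccccc2)C[C@@H](O[Si](C)(C)C(C)(C)C)[C@H](O[Si](CC)(CC)CC)[C@H](OC(=O)c2ccccc2)[C@H]1O[Si](CC)(CC)CC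
F10 | step 15 | tris-silyl alkene (3-O-TBS-4,6-di-O-TES ether of the target) | O=C(OCC1=C[C@@H](O[Si](C)(C)C(C)(C)C)[C@H](O[Si](CC)(CC)CC)[C@H](OC(=O)c2ccccc2)[C@H]1O[Si](CC)(CC)CC)c1ccccc1
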